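**Strategy.** The dimer is cut at the central C8–C8′ bond into two diastereomeric halves. In each half, the carbinol C2, the ring carbon C3, the exocyclic C7 and C8 (cis to C2 across C3=C7) can be the ring atoms of a butenolide fused to the cyclohexane (ring A or ring B), with C8 supplied by CO. One Ru3(CO)12-catalysed cyclocarbonylation of a silyl-capped ynal therefore forms C2–C3, C7–C8 and C8–O, closes both rings, locks the Z-alkylidene geometry and creates C2. Its precursor is methyl 2-formyl-2-methyl-7-(trimethylsilyl)hept-6-ynoate, whose two enantiomers (one per half) arise from a single enzymatically desymmetrised malonate half-ester.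

Key step: step 5

**Remarks.**
- Numbering: C1 quaternary carbon, C2 carbinol carbon, C3 ring alkylidene carbon, C4–C6 ring CH2, C7 exocyclic CH, C8 central CH2, C9 ketone carbon; primed numbers for ring B.
- Ring A (first ring of the target SMILES) is (1R,2R), with O-2 cis to the C1 methyl. Ring B is (1′S,2′R), with O-2′ cis to C9′. Both exocyclic alkenes are Z. Ring B is thus the C1 epimer of ring A, so the two halves need opposite enantiomers of the ynal and opposite C2 relative configurations.
- Assumption: pig liver esterase is taken to give the (R)-half-ester, as expected for long-chain 2-alkyl-2-methylmalonates. If the (S)-acid forms instead, the sequences of steps 3–4 and 10–12 are exchanged between the two series.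
- The cyclocarbonylation is run once per series (step 5 for ring A, step 13 for ring B). Each run is expected to give both C2 epimers. The crude pair is desilylated and then converged on the needed epimer by base equilibration of C2 with separation and return of the other epimer (steps 6 and 14).

**Route**

Step 1
Reactants: 1 dimethyl 2-methylmalonate; 2 (5-chloropent-1-yn-1-yl)trimethylsilane
Product: 3 dimethyl 2-methyl-2-[5-(trimethylsilyl)pent-4-yn-1-yl]malonate
Conditions: NaH, THF/DMF, 0 °C; then 2, NaI (cat.), 65 °C
Reagents that add atoms: none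
Why: SN2 malonic ester alkylation of the sodium enolate by the primary chloride, assisted by Finkelstein exchange with catalytic iodide; the quaternary carbon is not yet stereogenic.

Step 2
Reactants: 3 dimethyl 2-methyl-2-[5-(trimethylsilyl)pent-4-yn-1-yl]malonate
Product: 4 (R)-3-methoxy-2-methyl-3-oxo-2-[5-(trimethylsilyl)pent-4-yn-1-yl]propanoic acid (half-ester)
Conditions: pig liver esterase, phosphate buffer pH 7.5, DMSO (10 vol%), 25 °C
Reagents that add atoms: water, O
Why: Enzymatic desymmetrisation by hydrolysis of one enantiotopic ester sets C1 for both halves at neutral pH, which the silylalkyne tolerates; the optical purity should be checked and, if needed, raised by crystallising a 1-phenylethylammonium salt.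

Step 3
Reactants: 4 (R)-half-ester
Product: 6 methyl (R)-2-(hydroxymethyl)-2-methyl-7-(trimethylsilyl)hept-6-ynoate, via acid chloride 5 (not isolated)
Conditions: (COCl)2, DMF (cat.), CH2Cl2, 0 °C → rt; then NaBH4, THF/DMF, −20 → 0 °C
Reagents that add atoms: none
Why: Chemoselective reduction of the acid through its acid chloride (no α-hydrogen, so no ketene) with NaBH4 leaves the methyl ester, the silylalkyne and C1 untouched.

Step 4
Reactants: 6 methyl (R)-2-(hydroxymethyl)-2-methyl-7-(trimethylsilyl)hept-6-ynoate
Product: 7 methyl (R)-2-formyl-2-methyl-7-(trimethylsilyl)hept-6-ynoate (ynal, ring A enantiomer)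
Conditions: Dess–Martin periodinane, CH2Cl2, rt
Reagents that add atoms: none
Why: Dess–Martin oxidation of the neopentyl primary alcohol gives an aldehyde that cannot enolise, so C1 is configurationally safe.

Step 5
Reactants: 7 methyl (R)-2-formyl-2-methyl-7-(trimethylsilyl)hept-6-ynoate; 8 carbon monoxide
Product: 9 ring A α-silyl butenolide ester, methyl 7-methyl-2-oxo-3-(trimethylsilyl)-2,4,5,6,7,7a-hexahydro-1-benzofuran-7-carboxylate (C1 as in 7; lactone oxygen on C2 cis to the C1 methyl)
Conditions: Ru3(CO)12 (3 mol%), CO (10 atm), toluene, 160 °C; filtration through silica, C2 epimers not separated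
Reagents that add atoms: none
Why: Under CO, Ru3(CO)12 breaks up into zerovalent ruthenium carbonyl fragments that couple the aldehyde C=O and the alkyne oxidatively to an oxaruthenacyclopentene (C2–C3 bond), after which CO inserts into the Ru–C7 bond and C8–O reductive elimination releases the lactone and the catalyst. The closest known reaction type is the catalytic hetero-Pauson–Khand cyclocarbonylation of silyl-capped yne-aldehydes to fused bicyclic butenolides. The cyclohexane closes in the 6-exo-dig sense when C2 bonds to the proximal alkyne carbon C3, and the butenolide closes by the reductive elimination that joins C8 to the aldehyde oxygen, which forces C8 and C2 cis on C3=C7. C2 is the only new stereocentre and is set under substrate control by the neighbouring quaternary C1 (chair-like coupling with either CH3 or CO2Me axial), a weak bias, so the C2 epimer of 9 should form alongside it; the pair is carried on unseparated because step 6 converges it by equilibration of C2. The step needs ynal coupling to win over alkyne oligomerisation and aldehyde decarbonylation, which the bulky SiMe3 cap, the CO pressure and the non-enolisable quaternary C1 should secure, while the three-carbon tether fixes which alkyne carbon bonds to C2.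

Step 6
Reactants: 9 ring A α-silyl butenolide ester (used as obtained from step 5, together with its C2 epimer)
Product: 11 ring A butenolide ester, methyl 7-methyl-2-oxo-2,4,5,6,7,7a-hexahydro-1-benzofuran-7-carboxylate (lactone oxygen cis to the C1 methyl), via desilylated C2-epimer mixture 10 (not isolated)
Conditions: Bu4NF, AcOH (1:1), THF, 0 °C → rt; silica plug; then DBU (0.3 equiv), toluene, 50 °C; chromatography, unwanted C2 epimer returned to the DBU equilibration
Reagents that add atoms: none
Why: Fluoride protodesilylation of the α-silyl enoate gives the two C2-epimeric butenolides, and DBU then interconverts them by γ-deprotonation to the 2-oxidofuran and reprotonation, so that separation and re-equilibration of the unwanted epimer funnel the material into 11; C1 has no acidic hydrogen and is untouched.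

Step 7
Reactants: 11 ring A butenolide ester
Product: 12 ring A triol, (Z)-2-[2-hydroxy-3-(hydroxymethyl)-3-methylcyclohexylidene]ethan-1-ol (O-2 cis to the C1 methyl)
Conditions: i-Bu2AlH (excess), CH2Cl2, −78 → 0 °C; aq. KNaC4H4O6
Reagents that add atoms: none
Why: Hydride 1,2-reduction of the butenolide through lactol and hydroxy-enal to the (Z)-ene-diol, and of the ester to the neopentyl alcohol, with excess hydride and a non-acidic work-up to keep the lactol from dehydrating to a furan; the alkene geometry is inherited from the ring and no stereocentre is touched.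

Step 8
Reactants: 12 ring A triol
Product: 13 ring A acetal alcohol (4-methoxybenzylidene acetal bridging O-2 and O-9 as a 2-aryl-1,3-dioxane, aryl equatorial, acetal H cis to H-2; C8 allylic alcohol free)
Conditions: 4-MeOC6H4CH(OMe)2, PPTS (cat.), CH2Cl2, rt
Reagents that add atoms: 4-methoxybenzaldehyde dimethyl acetal, COc1ccc(cc1)C(OC)OC
Why: Acetalisation under thermodynamic control favours the six-membered dioxane of the 1,3-diol over the seven-membered acetal through O-8, so only the C8 alcohol stays free; the new acetal centre (aryl equatorial) is removed in step 20.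

Step 9
Reactants: 13 ring A acetal alcohol
Product: 15 ring A allylic bromide, via ring A mesylate 14 (not isolated)
Conditions: MsCl, Et3N, THF, −40 °C; then LiBr, −40 → 0 °C
Reagents that add atoms: lithium bromide, [Li+].[Br-]
Why: Mesylation of the primary allylic alcohol and SN2 displacement by bromide at low temperature should keep the Z geometry and avoid allylic transposition.

Step 10
Reactants: 4 (R)-half-ester
Product: 17 (S)-2-(hydroxymethyl)-2-methyl-7-(trimethylsilyl)hept-6-ynoic acid, via sodium carboxylate 16 (not isolated)
Conditions: NaH, THF, 0 °C; then LiBH4, THF, 0 → 40 °C; aq. HCl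
Reagents that add atoms: none
Why: LiBH4 reduces the methyl ester but not the carboxylate, which exchanges the oxidation levels of the two carbonyl carbons relative to step 3 (enantiodivergent use of one half-ester) without touching C1.

Step 11
Reactants: 17 (S)-2-(hydroxymethyl)-2-methyl-7-(trimethylsilyl)hept-6-ynoic acid
Product: 18 methyl (S)-2-(hydroxymethyl)-2-methyl-7-(trimethylsilyl)hept-6-ynoate
Conditions: MeI, KHCO3, DMF, rt
Reagents that add atoms: iodomethane, CI
Why: SN2 O-alkylation of the carboxylate gives the enantiomer of 6 under conditions too mild to affect the alcohol or the silylalkyne.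

Step 12
Reactants: 18 methyl (S)-2-(hydroxymethyl)-2-methyl-7-(trimethylsilyl)hept-6-ynoate
Product: 19 methyl (S)-2-formyl-2-methyl-7-(trimethylsilyl)hept-6-ynoate (ynal, ring B enantiomer)
Conditions: Dess–Martin periodinane, CH2Cl2, rt
Reagents that add atoms: none
Why: Dess–Martin oxidation as in step 4 gives the non-enolisable aldehyde with C1 intact.

Step 13
Reactants: 19 methyl (S)-2-formyl-2-methyl-7-(trimethylsilyl)hept-6-ynoate; 8 carbon monoxide
Product: 20 ring B α-silyl butenolide ester (C1 as in 19; lactone oxygen on C2 cis to the ester group)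
Conditions: Ru3(CO)12 (3 mol%), CO (10 atm), toluene, 160 °C; filtration through silica, C2 epimers not separated
Reagents that add atoms: none
Why: The same hetero-Pauson–Khand cyclocarbonylation as in step 5 on the enantiomeric ynal, where the epimer with the lactone oxygen cis to C9 is the one needed and the accompanying C2 epimer is carried on unseparated into the equilibration of step 14.

Step 14
Reactants: 20 ring B α-silyl butenolide ester (used as obtained from step 13, together with its C2 epimer)
Product: 22 ring B butenolide ester (lactone oxygen cis to the ester group), via desilylated C2-epimer mixture 21 (not isolated)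
Conditions: Bu4NF, AcOH (1:1), THF, 0 °C → rt; silica plug; then DBU (0.3 equiv), toluene, 50 °C; chromatography, unwanted C2 epimer returned to the DBU equilibration
Reagents that add atoms: none
Why: Protodesilylation and DBU-mediated γ-epimerisation through the 2-oxidofuran as in step 6, with separation of the epimer needed for ring B and return of the other; C1 is untouched.

Step 15
Reactants: 22 ring B butenolide ester
Product: 23 ring B triol, (Z)-2-[2-hydroxy-3-(hydroxymethyl)-3-methylcyclohexylidene]ethan-1-ol (O-2 cis to C9)
Conditions: i-Bu2AlH (excess), CH2Cl2, −78 → 0 °C; aq. KNaC4H4O6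
Reagents that add atoms: none
Why: Hydride reduction of lactone and ester as in step 7, with the Z geometry inherited from the ring.

Step 16
Reactants: 23 ring B triol
Product: 24 ring B acetal alcohol (4-methoxybenzylidene acetal bridging O-2 and O-9, aryl equatorial, acetal H cis to H-2; C8 alcohol free)
Conditions: 4-MeOC6H4CH(OMe)2, PPTS (cat.), CH2Cl2, rt
Reagents that add atoms: 4-methoxybenzaldehyde dimethyl acetal, COc1ccc(cc1)C(OC)OC
Why: Thermodynamic acetalisation of the 1,3-diol as in step 8, here giving the cis-fused dioxane with the aryl group equatorial.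

Step 17
Reactants: 24 ring B acetal alcohol
Product: 27 ring B allylic phenyl sulfone, via ring B mesylate 25 (not isolated), via ring B bromide 26 (not isolated)
Conditions: MsCl, Et3N, THF, −40 °C; LiBr, −40 → 0 °C; then PhSO2Na, DMF, rt
Reagents that add atoms: sodium benzenesulfinate, [Na+].[O-]S(=O)c1ccccc1
Why: Mesylation, bromide exchange and SN2 S-alkylation of the sulfinate in one flask, where the soft allylic bromide directs attack through sulfur and the primary position disfavours allylic shift.

Step 18
Reactants: 27 ring B allylic phenyl sulfone; 15 ring A allylic bromide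
Product: 28 coupled bis-acetal sulfone (C8–C8′ bond formed; PhSO2 on C8′ as a mixture of epimers)
Conditions: LiN(SiMe3)2, THF/DMPU, −78 °C; then 15, −78 → −30 °C
Reagents that add atoms: none
Why: α-Alkylation of the lithiated allylic sulfone by the primary allylic bromide (SN2) joins the halves with both Z-alkenes intact; the new sulfone-bearing centre is removed in step 19.

Step 19
Reactants: 28 coupled bis-acetal sulfone
Product: 29 bis-acetal 1,5-diene (ring A and ring B linked by C8H2–C8′H2)
Conditions: PdCl2(dppp) (5 mol%; dppp = 1,3-bis(diphenylphosphino)propane), LiBHEt3, THF, 0 °C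
Reagents that add atoms: none
Why: Palladium-catalysed reductive desulfonylation, in which the divalent palladium precatalyst is reduced to zerovalent palladium that ionises the allylic sulfone to a π-allyl complex and hydride is delivered to the less hindered terminus C8′; position and geometry of C3′=C7′ should hold because syn/anti exchange at the fully substituted C3′ terminus is slow.

Step 20
Reactants: 29 bis-acetal 1,5-diene
Product: 30 bis-PMB ether diol (O-2 and O-2′ as 4-methoxybenzyl ethers; C9 and C9′ primary alcohols)
Conditions: i-Bu2AlH, CH2Cl2, −78 → 0 °C; aq. KNaC4H4O6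
Reagents that add atoms: none
Why: Regioselective reductive opening of the 4-methoxybenzylidene acetals, in which aluminium coordinates the less hindered primary oxygen so that each acetal gives the free primary alcohol and the PMB ether on the secondary O-2.

Step 21
Reactants: 30 bis-PMB ether diol
Product: 31 bis-PMB ether dialdehyde
Conditions: Dess–Martin periodinane, pyridine, CH2Cl2, 0 °C → rt
Reagents that add atoms: none
Why: Dess–Martin oxidation of both neopentyl alcohols gives aldehydes without α-hydrogen, so neither epimerisation at C1 nor β-elimination of the PMB ether is possible.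

Step 22
Reactants: 31 bis-PMB ether dialdehyde; 32 allylmagnesium bromide
Product: 33 bis(homoallylic alcohol) (C9 and C9′ carbinols as mixtures of epimers)
Conditions: CH2=CHCH2MgBr (excess, one equivalent consumed per aldehyde), Et2O/THF, −78 °C; then H2O
Reagents that add atoms: allylmagnesium bromide (second equivalent of 32), C=CC[Mg]Br
Why: Grignard 1,2-addition of the allyl reagent through a cyclic transition state tolerates the two hindered aldehydes; the new carbinol centres are erased in step 24.

Step 23
Reactants: 33 bis(homoallylic alcohol); 34 2-methylbut-2-ene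
Product: 35 bis(prenyl carbinol)
Conditions: second-generation Grubbs catalyst (5 mol%), 2-methylbut-2-ene (excess)/CH2Cl2, 35 °C
Reagents that add atoms: 2-methylbut-2-ene (second equivalent of 34), CC=C(C)C
Why: Olefin cross-metathesis of the two monosubstituted alkenes with 2-methylbut-2-ene installs the prenyl termini with loss of propene; the hindered exocyclic alkenes should stay inert, since ring closure onto them would need a bridgehead alkene.

Step 24
Reactants: 35 bis(prenyl carbinol)
Product: 36 bis-PMB ether of the target (C9 and C9′ ketones)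
Conditions: Dess–Martin periodinane, pyridine, CH2Cl2, 0 °C
Reagents that add atoms: none
Why: Buffered Dess–Martin oxidation of the secondary homoallylic alcohols gives the β,γ-unsaturated ketones under non-basic conditions that should not move the double bond into conjugation.

Step 25
Reactants: 36 bis-PMB ether of the target
Product: 37 CNP0297042.3
Conditions: DDQ, CH2Cl2/pH 7 phosphate buffer, 0 °C
Reagents that add atoms: none
Why: Oxidative PMB ether cleavage by DDQ (hydride abstraction, then hydrolysis of the oxocarbenium ion) at neutral pH avoids the retro-aldol and enone-isomerisation pathways that base would open in the β-hydroxy ketones.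

**Compound list**

1 | dimethyl 2-methylmalonate | COC(=O)C(C)C(=O)OC | starting material
2 | (5-chloropent-1-yn-1-yl)trimethylsilane | C[Si](C)(C)C#CCCCCl | starting material
3 | dimethyl 2-methyl-2-[5-(trimethylsilyl)pent-4-yn-1-yl]malonate | COC(=O)C(C)(CCCC#C[Si](C)(C)C)C(=O)OC | intermediate
4 | (R)-3-methoxy-2-methyl-3-oxo-2-[5-(trimethylsilyl)pent-4-yn-1-yl]propanoic acid | COC(=O)[C@](C)(CCCC#C[Si](C)(C)C)C(=O)O | intermediate
5 | acid chloride of 4, methyl 2-(chlorocarbonyl)-2-methyl-7-(trimethylsilyl)hept-6-ynoate | COC(=O)[C@](C)(CCCC#C[Si](C)(C)C)C(Cl)=O | intermediate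
6 | methyl (R)-2-(hydroxymethyl)-2-methyl-7-(trimethylsilyl)hept-6-ynoate | COC(=O)[C@](C)(CCCC#C[Si](C)(C)C)CO | intermediate
7 | methyl (R)-2-formyl-2-methyl-7-(trimethylsilyl)hept-6-ynoate | COC(=O)[C@](C)(CCCC#C[Si](C)(C)C)C=O | intermediate
8 | carbon monoxide | [C-]#[O+] | starting material
9 | ring A α-silyl butenolide ester (lactone O cis to C1 methyl) | COC(=O)[C@]1(C)CCCC2=C([Si](C)(C)C)C(=O)O[C@@H]12 | intermediate
10 | desilylated ring A butenolide ester, mixture of C2 epimers | COC(=O)[C@]1(C)CCCC2=CC(=O)OC12 | intermediate
11 | ring A butenolide ester (lactone O cis to C1 methyl) | COC(=O)[C@]1(C)CCCC2=CC(=O)O[C@@H]12 | intermediate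
12 | ring A triol | OC[C@]1(C)CCC/C(=C/CO)[C@H]1O | intermediate
13 | ring A acetal alcohol | COc1ccc(cc1)[C@H]2OC[C@]3(C)CCC/C(=C/CO)[C@H]3O2 | intermediate
14 | ring A allylic mesylate | COc1ccc(cc1)[C@H]2OC[C@]3(C)CCC/C(=C/COS(C)(=O)=O)[C@H]3O2 | intermediate
15 | ring A allylic bromide | COc1ccc(cc1)[C@H]2OC[C@]3(C)CCC/C(=C/CBr)[C@H]3O2 | intermediate
16 | sodium carboxylate of 4 | COC(=O)[C@](C)(CCCC#C[Si](C)(C)C)C(=O)[O-].[Na+] | intermediate
17 | (S)-2-(hydroxymethyl)-2-methyl-7-(trimethylsilyl)hept-6-ynoic acid | OC[C@](C)(CCCC#C[Si](C)(C)C)C(=O)O | intermediate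
18 | methyl (S)-2-(hydroxymethyl)-2-methyl-7-(trimethylsilyl)hept-6-ynoate | COC(=O)[C@@](C)(CCCC#C[Si](C)(C)C)CO | intermediate
19 | methyl (S)-2-formyl-2-methyl-7-(trimethylsilyl)hept-6-ynoate | COC(=O)[C@@](C)(CCCC#C[Si](C)(C)C)C=O | intermediate
20 | ring B α-silyl butenolide ester (lactone O cis to ester) | COC(=O)[C@@]1(C)CCCC2=C([Si](C)(C)C)C(=O)O[C@@H]12 | intermediate
21 | desilylated ring B butenolide ester, mixture of C2 epimers | COC(=O)[C@@]1(C)CCCC2=CC(=O)OC12 | intermediate
22 | ring B butenolide ester (lactone O cis to ester) | COC(=O)[C@@]1(C)CCCC2=CC(=O)O[C@@H]12 | intermediate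
23 | ring B triol | OC[C@@]1(C)CCC/C(=C/CO)[C@H]1O | intermediate
24 | ring B acetal alcohol | COc1ccc(cc1)[C@H]2OC[C@@]3(C)CCC/C(=C/CO)[C@H]3O2 | intermediate
25 | ring B allylic mesylate | COc1ccc(cc1)[C@H]2OC[C@@]3(C)CCC/C(=C/COS(C)(=O)=O)[C@H]3O2 | intermediate
26 | ring B allylic bromide | COc1ccc(cc1)[C@H]2OC[C@@]3(C)CCC/C(=C/CBr)[C@H]3O2 | intermediate
27 | ring B allylic phenyl sulfone | COc1ccc(cc1)[C@H]2OC[C@@]3(C)CCC/C(=C/CS(=O)(=O)c4ccccc4)[C@H]3O2 | intermediate
28 | coupled bis-acetal sulfone (C8′ epimers) | COc1ccc(cc1)[C@H]2OC[C@]3(C)CCC/C(=C/CC(S(=O)(=O)c4ccccc4)/C=C5/CCC[C@]6(C)CO[C@H](c7ccc(OC)cc7)O[C@H]56)[C@H]3O2 | intermediate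
29 | bis-acetal 1,5-diene | COc1ccc(cc1)[C@H]2OC[C@]3(C)CCC/C(=C/CC/C=C4/CCC[C@]5(C)CO[C@H](c6ccc(OC)cc6)O[C@H]45)[C@H]3O2 | intermediate
30 | bis-PMB ether diol | OC[C@]1(C)CCC/C(=C/CC/C=C2/CCC[C@](C)(CO)[C@@H]2OCc3ccc(OC)cc3)[C@H]1OCc4ccc(OC)cc4 | intermediate
31 | bis-PMB ether dialdehyde | O=C[C@]1(C)CCC/C(=C/CC/C=C2/CCC[C@](C)(C=O)[C@@H]2OCc3ccc(OC)cc3)[C@H]1OCc4ccc(OC)cc4 | intermediate
32 | allylmagnesium bromide | C=CC[Mg]Br | starting material
33 | bis(homoallylic alcohol) (C9, C9′ epimer mixture) | C=CCC(O)[C@]1(C)CCC/C(=C/CC/C=C2/CCC[C@](C)(C(O)CC=C)[C@@H]2OCc3ccc(OC)cc3)[C@H]1OCc4ccc(OC)cc4 | intermediate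
34 | 2-methylbut-2-ene | CC=C(C)C | starting material
35 | bis(prenyl carbinol) (C9, C9′ epimer mixture) | CC(C)=CCC(O)[C@]1(C)CCC/C(=C/CC/C=C2/CCC[C@](C)(C(O)CC=C(C)C)[C@@H]2OCc3ccc(OC)cc3)[C@H]1OCc4ccc(OC)cc4 | intermediate
36 | bis-PMB ether of the target | CC(C)=CCC(=O)[C@]1(C)CCC/C(=C/CC/C=C2/CCC[C@](C)(C(=O)CC=C(C)C)[C@@H]2OCc3ccc(OC)cc3)[C@H]1OCc4ccc(OC)cc4 | intermediate
37 | CNP0297042.3 | CC(C)=CCC(=O)[C@]1(C)CCC/C(=C/CC/C=C2/CCC[C@](C)(C(=O)CC=C(C)C)[C@@H]2O)[C@H]1O | target

**Step count.** 25 steps in total, with the cyclocarbonylation run once in each series (steps 5 and 13). Longest linear sequence: 18 steps (1, 2, 10–25).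

**Steps most likely to fail**

Step 5 (and its mirror-image twin, step 13). Oxidative coupling to the six-membered ring may be slow at the hindered, ester-flanked aldehyde, so that aldehyde decarbonylation and alkyne oligomerisation compete at 160 °C. Low facial selectivity at C2 is already absorbed by the equilibrations of steps 6 and 14. The fallback builds the same butenolide stepwise by an intramolecular Nozaki–Hiyama–Kishi reaction and sets out from 6. K2CO3 in MeOH removes the silyl cap to give methyl (R)-2-(hydroxymethyl)-2-methylhept-6-ynoate F1. Oxidative methoxycarbonylation of the terminal alkyne (PdCl2 cat., CuCl2, NaOAc, CO 1 atm, MeOH) gives dimethyl (R)-2-(hydroxymethyl)-2-methyloct-6-ynedioate F2. Dess–Martin oxidation gives dimethyl (R)-2-formyl-2-methyloct-6-ynedioate F3, and anti-hydroiodination (NaI, AcOH, 70 °C) gives dimethyl (R,Z)-2-formyl-6-iodo-2-methyloct-6-enedioate F4. CrCl2 with catalytic NiCl2 in DMF then adds the alkenylchromium to the aldehyde (closing the cyclohexane) and the alkoxide lactonises onto the cis ester. This returns to the route at the C2-epimer mixture 10, which the DBU stage of step 6 converts into 11. Run from 18, the same sequence passes through methyl (S)-2-(hydroxymethyl)-2-methylhept-6-ynoate F5, dimethyl (S)-2-(hydroxymethyl)-2-methyloct-6-ynedioate F6, dimethyl (S)-2-formyl-2-methyloct-6-ynedioate F7 and dimethyl (S,Z)-2-formyl-6-iodo-2-methyloct-6-enedioate F8 and rejoins at 21.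

Step 2. The esterase may discriminate poorly between the enantiotopic esters for this side chain, which would carry both halves forward in low optical purity and give diastereomeric dimers at the union. The fallback replaces desymmetrisation by resolution and sets out from 3. Mono-reduction with LiAlH(OtBu)3 in refluxing THF gives racemic methyl 2-(hydroxymethyl)-2-methyl-7-(trimethylsilyl)hept-6-ynoate F9. Preparative chromatography on a chiral stationary phase separates it into 6 and 18, which re-enter the route at steps 4 and 12, so steps 2, 3, 10 and 11 are not needed.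

Step 19. Hydride delivery to the wrong terminus or syn/anti exchange in the π-allylpalladium intermediate would erode the position or the Z geometry of the ring B alkene, and the reduction may stall. The fallback avoids the sulfone altogether and sets out from 24 and 15. Compound 24 is converted through mesylate 25 (MsCl, Et3N, then LiCl, THF, 0 °C) into the ring B allylic chloride F10. Activated barium (from BaI2 and lithium biphenylide, THF, −78 °C) turns this into the ring B allylbarium chloride F11, which couples at its α-carbon with bromide 15 at −78 °C with retention of both alkene geometries. This gives 29 directly and bypasses steps 17–19.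

**Further compounds**

F1 | step 5 | methyl (R)-2-(hydroxymethyl)-2-methylhept-6-ynoate | COC(=O)[C@](C)(CCCC#C)CO
F2 | step 5 | dimethyl (R)-2-(hydroxymethyl)-2-methyloct-6-ynedioate | COC(=O)[C@](C)(CCCC#CC(=O)OC)CO
F3 | step 5 | dimethyl (R)-2-formyl-2-methyloct-6-ynedioate | COC(=O)[C@](C)(CCCC#CC(=O)OC)C=O
F4 | step 5 | dimethyl (R,Z)-2-formyl-6-iodo-2-methyloct-6-enedioate | COC(=O)[C@](C)(CCC/C(I)=C/C(=O)OC)C=O
F5 | step 5 | methyl (S)-2-(hydroxymethyl)-2-methylhept-6-ynoate | COC(=O)[C@@](C)(CCCC#C)CO
F6 | step 5 | dimethyl (S)-2-(hydroxymethyl)-2-methyloct-6-ynedioate | COC(=O)[C@@](C)(CCCC#CC(=O)OC)CO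
F7 | step 5 | dimethyl (S)-2-formyl-2-methyloct-6-ynedioate | COC(=O)[C@@](C)(CCCC#CC(=O)OC)C=O
F8 | step 5 | dimethyl (S,Z)-2-formyl-6-iodo-2-methyloct-6-enedioate | COC(=O)[C@@](C)(CCC/C(I)=C/C(=O)OC)C=O
F9 | step 2 | racemic methyl 2-(hydroxymethyl)-2-methyl-7-(trimethylsilyl)hept-6-ynoate | COC(=O)C(C)(CCCC#C[Si](C)(C)C)CO
F10 | step 19 | ring B allylic chloride | COc1ccc(cc1)[C@H]2OC[C@@]3(C)CCC/C(=C/CCl)[C@H]3O2
F11 | step 19 | ring B allylbarium chloride | COc1ccc(cc1)[C@H]2OC[C@@]3(C)CCC/C(=C/C[Ba]Cl)[C@H]3O2
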